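## Retrosynthetic overview

1. The last bond cut is the C–C bond between the peroxide-bearing quaternary carbon and the side chain, giving a bicyclic methoxy peroxyketal (core) and a side-chain alkylzinc reagent that carries a (trimethylsilyl)methyl spectator group. The chain is expected to enter cis to the lactone oxygen, which fixes this centre.
2. The key disconnection is the pair of peroxide C–O bonds of the core. The O–CH bond at the ring fusion comes from an intramolecular peroxy-Michael addition onto a butenolide; the O–C(ketal) bond comes from methanol trapping of the carbonyl oxide formed by ozonolysis of a methallyl group.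
3. The butenolide goes back, by Z-olefination and lactonisation, to the tertiary α-hydroxy ester from an asymmetric carbonyl-ene reaction of methyl pyruvate with isobutylene. This sets the methyl-bearing ring-fusion carbon.
4. The side chain comes from 1-bromo-6-chlorohexane and acetylide, then hydroboration and Suzuki–Miyaura coupling with (E)-β-bromostyrene for the (E,E)-diene, then magnesium insertion and transmetalation to zinc.
5. Ring order: lactone ring first (step 4), 1,2-dioxane ring second (step 5), side chain attached last (step 9).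

Assumption: locants follow the fused numbering O1, O2, C3, C4, C4a, O5, C6, C7, C7a of furo[3,2-c][1,2]dioxin-6-one, so the target is the (3S,4aR,7aR) isomer; (R,R)-tBu-box is 2,2′-(propane-2,2-diyl)bis[(4R)-4-tert-butyl-4,5-dihydro-1,3-oxazole].

## Route

Step 1
Reactants: 1 methyl pyruvate; 2 isobutylene (2-methylpropene)
Product: 3 methyl (2R)-2-hydroxy-2,4-dimethylpent-4-enoate
Conditions: [Cu((R,R)-tBu-box)](SbF6)2 (10 mol%), CH2Cl2, 40 °C, sealed tube
Reagents that add atoms: none
Why: Bis(oxazoline)–copper-catalysed asymmetric carbonyl-ene reaction in which the pyruvate chelates the divalent copper centre so that only one ketone face is open to the alkene, and the (R,R)-ligand (the (S,S)-ligand is known to give (S)-carbinols) sets the (R) quaternary carbinol that becomes C4a.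

Step 2
Reactants: 3 methyl (2R)-2-hydroxy-2,4-dimethylpent-4-enoate
Product: 4 methyl (2R)-2,4-dimethyl-2-[(triethylsilyl)oxy]pent-4-enoate
Conditions: TESOTf, 2,6-lutidine, CH2Cl2, 0 °C
Reagents that add atoms: triethylsilyl trifluoromethanesulfonate, CC[Si](CC)(CC)OS(=O)(=O)C(F)(F)F
Why: O-Silylation of the hindered tertiary alcohol with a silyl triflate lets the following hydride reduction stop cleanly at the aldehyde, and the stereocentre is not touched.

Step 3
Reactants: 4 methyl (2R)-2,4-dimethyl-2-[(triethylsilyl)oxy]pent-4-enoate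
Product: 5 (2R)-2,4-dimethyl-2-[(triethylsilyl)oxy]pent-4-enal
Conditions: i-Bu2AlH (1.1 equiv), CH2Cl2, −78 °C; aqueous KNaC4H4O6 work-up
Reagents that add atoms: none
Why: Low-temperature i-Bu2AlH half-reduction of an α-silyloxy ester, whose tetrahedral aluminium hemiacetal survives at −78 °C and releases the aldehyde only on work-up, with no epimerisable centre present.

Step 4
Reactants: 5 (2R)-2,4-dimethyl-2-[(triethylsilyl)oxy]pent-4-enal; 6 ethyl 2-(diphenoxyphosphoryl)acetate
Product: 8 (5R)-5-methyl-5-(2-methylprop-2-en-1-yl)furan-2(5H)-one, via Z-enoate 7 (not isolated)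
Conditions: NaH, THF, −78 → 0 °C; then 1 M HCl, THF, rt
Reagents that add atoms: none
Why: Z-selective Horner–Wadsworth–Emmons olefination (Ando diaryl phosphonate) gives the cis-enoate, and acid then cleaves the silyl ether so that the cis-γ-hydroxy ester lactonises to the butenolide (the lactone ring) without creating a new stereocentre.

Step 5
Reactants: 8 (5R)-5-methyl-5-(2-methylprop-2-en-1-yl)furan-2(5H)-one
Product: 10 (4aR,7aR)-3-methoxy-3,4a-dimethyl-4,4a,7,7a-tetrahydro-3H-furo[3,2-c][1,2]dioxin-6-one (both C3 epimers), via hydroperoxy ketal 9 (not isolated)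
Conditions: O3, CH2Cl2–MeOH (4:1), −78 °C; then Et2NH (0.3 equiv), CF3CH2OH, rt
Reagents that add atoms: ozone, O=[O+][O-]; methanol, CO
Why: Ozone cleaves only the electron-rich 1,1-disubstituted alkene, methanol traps the Criegee carbonyl oxide as α-methoxy hydroperoxide 9, and amine-catalysed intramolecular peroxy-Michael (oxa-Michael) addition closes the 1,2-dioxane ring; because the hydroperoxide is tethered to the γ-carbon of the butenolide it can reach the β-carbon only from its own face, which gives the cis ring fusion and sets C7a as (R), while the configuration at the ketal carbon does not matter.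

Step 6
Reactants: 11 1-bromo-6-chlorohexane; 12 lithium acetylide–ethylenediamine complex (LiC≡CH·H2NCH2CH2NH2)
Product: 13 8-chlorooct-1-yne
Conditions: DMSO, 10 °C → rt
Reagents that add atoms: none
Why: SN2 alkylation of the acetylide at the carbon–bromine bond, bromide being displaced much faster than chloride in DMSO.

Step 7
Reactants: 13 8-chlorooct-1-yne; 14 (E)-(2-bromoethenyl)benzene
Product: 16 [(1E,3E)-10-chlorodeca-1,3-dien-1-yl]benzene, via alkenyl catecholboronate 15 (not isolated)
Conditions: catecholborane, neat, 70 °C; then 14, Pd(PPh3)4 (3 mol%), 2 M NaOH (aq), THF, 60 °C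
Reagents that add atoms: none
Why: syn-Hydroboration of the terminal alkyne gives the (E)-alkenylboronate and Suzuki–Miyaura coupling with the (E)-alkenyl bromide proceeds with retention at both partners to give the (E,E)-diene, while the primary alkyl chloride is inert to Pd(PPh3)4 (zerovalent palladium).

Step 8
Reactants: 16 [(1E,3E)-10-chlorodeca-1,3-dien-1-yl]benzene
Product: 19 [(7E,9E)-10-phenyldeca-7,9-dien-1-yl][(trimethylsilyl)methyl]zinc (used as a toluene solution), via alkylmagnesium chloride 17 (not isolated), via alkylzinc chloride 18 (not isolated)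
Conditions: Mg, I2 (cat.), THF, 65 °C; then ZnCl2 (1.0 equiv), 0 °C; then Me3SiCH2Li (1.0 equiv), −30 → 0 °C; THF exchanged for toluene, salts filtered off under argon
Reagents that add atoms: zinc chloride, Cl[Zn]Cl; (trimethylsilyl)methyllithium, [Li]C[Si](C)(C)C
Why: Magnesium insertion into the primary chloride (Grignard formation), transmetalation with one equivalent of ZnCl2 and capping of the alkylzinc chloride with Me3SiCH2Li give a mixed diorganozinc in which the (trimethylsilyl)methyl group is a non-transferable ligand, so the single side chain on zinc is the one delivered, and this soft alkyl donor leaves lactones and dialkyl peroxides alone at low temperature.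

Step 9
Reactants: 10 (4aR,7aR)-3-methoxy-3,4a-dimethyl-4,4a,7,7a-tetrahydro-3H-furo[3,2-c][1,2]dioxin-6-one; 19 [(7E,9E)-10-phenyldeca-7,9-dien-1-yl][(trimethylsilyl)methyl]zinc
Product: 21 plakortolide Q, via peroxycarbenium triflate 20 (not isolated)
Conditions: 19 (1.5 equiv), TMSOTf (1.2 equiv), CH2Cl2–toluene, −78 → −30 °C
Reagents that add atoms: none
Why: Proposed new method: TMSOTf ionises the ketal methoxy group of 10 to the cyclic peroxycarbenium ion 20, a six-membered oxocarbenium-type half-chair in which the lactone C–O bond at C4a is pseudoaxial (electrostatically favoured) and the C4a methyl and C7a methylene are pseudoequatorial, so the primary alkyl group of 19 (the (trimethylsilyl)methyl group stays on zinc) is delivered along the axial trajectory to the face syn to the lactone oxygen, which puts the incoming chain cis to that oxygen and the resident methyl trans and so gives the (3S) centre, the two near-identical alkyl groups being told apart by order of introduction and not by size; the closest known reactions are the Lewis-acid-mediated Hosomi–Sakurai allylation of peroxyketals through peroxycarbenium ions and the alkylation of ordinary oxocarbenium ions by dialkylzinc or trialkylaluminium reagents in molecules carrying an intact peroxide, but an sp3 organozinc has not been added to a peroxycarbenium ion.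

## Compound list

1 | methyl pyruvate (methyl 2-oxopropanoate) | COC(=O)C(C)=O | starting material
2 | isobutylene (2-methylpropene) | CC(C)=C | starting material
3 | methyl (2R)-2-hydroxy-2,4-dimethylpent-4-enoate | COC(=O)[C@](C)(O)CC(C)=C | intermediate
4 | methyl (2R)-2,4-dimethyl-2-[(triethylsilyl)oxy]pent-4-enoate | COC(=O)[C@](C)(O[Si](CC)(CC)CC)CC(C)=C | intermediate
5 | (2R)-2,4-dimethyl-2-[(triethylsilyl)oxy]pent-4-enal | O=C[C@](C)(O[Si](CC)(CC)CC)CC(C)=C | intermediate
6 | ethyl 2-(diphenoxyphosphoryl)acetate | CCOC(=O)CP(=O)(Oc1ccccc1)Oc1ccccc1 | starting material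
7 | ethyl (2Z,4R)-4,6-dimethyl-4-[(triethylsilyl)oxy]hepta-2,6-dienoate | CCOC(=O)/C=C\[C@](C)(O[Si](CC)(CC)CC)CC(C)=C | intermediate (not isolated)
8 | (5R)-5-methyl-5-(2-methylprop-2-en-1-yl)furan-2(5H)-one | C=C(C)C[C@@]1(C)OC(=O)C=C1 | intermediate
9 | (5R)-5-(2-hydroperoxy-2-methoxypropyl)-5-methylfuran-2(5H)-one (both epimers at the ketal carbon) | COC(C)(OO)C[C@@]1(C)OC(=O)C=C1 | intermediate (not isolated)
10 | (4aR,7aR)-3-methoxy-3,4a-dimethyl-4,4a,7,7a-tetrahydro-3H-furo[3,2-c][1,2]dioxin-6-one (cis-fused, both C3 epimers) | COC1(C)C[C@@]2(C)OC(=O)C[C@H]2OO1 | intermediate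
11 | 1-bromo-6-chlorohexane | ClCCCCCCBr | starting material
12 | lithium acetylide–ethylenediamine complex | [Li+].[C-]#C.NCCN | starting material
13 | 8-chlorooct-1-yne | C#CCCCCCCCl | intermediate
14 | (E)-(2-bromoethenyl)benzene ((E)-β-bromostyrene) | Br/C=C/c1ccccc1 | starting material
15 | 2-[(1E)-8-chlorooct-1-en-1-yl]-1,3,2-benzodioxaborole | ClCCCCCC/C=C/B1Oc2ccccc2O1 | intermediate (not isolated)
16 | [(1E,3E)-10-chlorodeca-1,3-dien-1-yl]benzene | ClCCCCCC/C=C/C=C/c1ccccc1 | intermediate
17 | [(7E,9E)-10-phenyldeca-7,9-dien-1-yl]magnesium chloride | Cl[Mg]CCCCCC/C=C/C=C/c1ccccc1 | intermediate (not isolated)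
18 | [(7E,9E)-10-phenyldeca-7,9-dien-1-yl]zinc chloride | Cl[Zn]CCCCCC/C=C/C=C/c1ccccc1 | intermediate (not isolated)
19 | [(7E,9E)-10-phenyldeca-7,9-dien-1-yl][(trimethylsilyl)methyl]zinc | C[Si](C)(C)C[Zn]CCCCCC/C=C/C=C/c1ccccc1 | intermediate
20 | (4aR,7aR)-3,4a-dimethyl-6-oxo-4,4a,7,7a-tetrahydro-6H-furo[3,2-c][1,2]dioxin-3-ylium trifluoromethanesulfonate (cyclic peroxycarbenium ion) | C[C+]1C[C@@]2(C)OC(=O)C[C@H]2OO1.[O-]S(=O)(=O)C(F)(F)F | intermediate (not isolated)
21 | plakortolide Q, (3S,4aR,7aR)-3,4a-dimethyl-3-[(7E,9E)-10-phenyldeca-7,9-dien-1-yl]-4,4a,7,7a-tetrahydro-3H-furo[3,2-c][1,2]dioxin-6-one | C[C@]1(CCCCCC/C=C/C=C/c2ccccc2)C[C@@]2(C)OC(=O)C[C@H]2OO1 | target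

## Step count and risks

Total step count: 9. Longest linear sequence: 6 (steps 1, 2, 3, 4, 5 and 9); the side-chain branch (steps 6, 7, 8) joins at step 9.

The three steps most likely to fail are steps 9, 5 and 1.

**Step 9 (the new alkylation).** The mixed alkylzinc may be too weak a nucleophile for the peroxycarbenium ion, may reduce it by β-hydride transfer, or may pass on the (trimethylsilyl)methyl group in place of the chain. The ion may also rearrange with O–O cleavage before it is trapped. The fallback uses only known reactions, sets out from 10 and comes back at 21. Hosomi–Sakurai allylation of the peroxyketal (allyltrimethylsilane, TMSOTf, CH2Cl2, −78 °C), which should follow the same facial preference, gives (3S,4aR,7aR)-3,4a-dimethyl-3-(prop-2-en-1-yl)-4,4a,7,7a-tetrahydro-3H-furo[3,2-c][1,2]dioxin-6-one F1. Hydroboration of its terminal alkene with 9-BBN (THF, 0 °C to rt) gives (3S,4aR,7aR)-3-[3-(9-borabicyclo[3.3.1]nonan-9-yl)propyl]-3,4a-dimethyl-4,4a,7,7a-tetrahydro-3H-furo[3,2-c][1,2]dioxin-6-one F2. This is coupled without isolation in an alkyl–alkyl Suzuki–Miyaura reaction (Pd(OAc)2, PCy3, K3PO4·H2O, THF, rt) with [(1E,3E)-7-bromohepta-1,3-dien-1-yl]benzene F3, itself made by Horner–Wadsworth–Emmons olefination of 4-bromobutanal with diethyl cinnamylphosphonate, to give 21.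

**Step 5 (ozonolysis and peroxy-Michael closure).** The primary ozonide can also fragment the other way, to the ketone and formaldehyde oxide, and over-ozonolysis of the butenolide is possible. The fallback sets out from 8 and comes back at 9, which is then cyclised to 10 exactly as in step 5. Ozonolysis with reductive work-up (O3, CH2Cl2, −78 °C; Me2S) gives (5R)-5-methyl-5-(2-oxopropyl)furan-2(5H)-one F4. Acid-catalysed perketalisation of this ketone (urea–H2O2, Sc(OTf)3 (cat.), MeOH, rt) gives 9.

**Step 1 (asymmetric ene reaction).** Pyruvate and gaseous isobutylene are a sluggish pair, and the ee of everything downstream rests on this step. The fallback sets out from 1 and comes back at 3. Mukaiyama aldol addition of 2-(trimethylsilyloxy)propene to 1 with the same catalyst [Cu((R,R)-tBu-box)](SbF6)2 (CH2Cl2, −78 °C), a much more reactive nucleophile on the same chelate, gives methyl (2R)-2-methyl-4-oxo-2-[(trimethylsilyl)oxy]pentanoate F5. Wittig methylenation of the ketone (Ph3P=CH2, THF, 0 °C) gives methyl (2R)-2,4-dimethyl-2-[(trimethylsilyl)oxy]pent-4-enoate F6. K2CO3 in MeOH then removes the silyl group to give 3.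

## Further compounds

F1 | step 9 | (3S,4aR,7aR)-3,4a-dimethyl-3-(prop-2-en-1-yl)-4,4a,7,7a-tetrahydro-3H-furo[3,2-c][1,2]dioxin-6-one | C[C@]1(CC=C)C[C@@]2(C)OC(=O)C[C@H]2OO1
F2 | step 9 | (3S,4aR,7aR)-3-[3-(9-borabicyclo[3.3.1]nonan-9-yl)propyl]-3,4a-dimethyl-4,4a,7,7a-tetrahydro-3H-furo[3,2-c][1,2]dioxin-6-one | C[C@]1(CCCB3C4CCCC3CCC4)C[C@@]2(C)OC(=O)C[C@H]2OO1
F3 | step 9 | [(1E,3E)-7-bromohepta-1,3-dien-1-yl]benzene | BrCCC/C=C/C=C/c1ccccc1
F4 | step 5 | (5R)-5-methyl-5-(2-oxopropyl)furan-2(5H)-one | CC(=O)C[C@@]1(C)OC(=O)C=C1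
F5 | step 1 | methyl (2R)-2-methyl-4-oxo-2-[(trimethylsilyl)oxy]pentanoate | COC(=O)[C@](C)(O[Si](C)(C)C)CC(C)=O
F6 | step 1 | methyl (2R)-2,4-dimethyl-2-[(trimethylsilyl)oxy]pent-4-enoate | COC(=O)[C@](C)(O[Si](C)(C)C)CC(C)=C
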